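**Plan**

1. Retrosynthesis: the C8–O ester bond and the four oxirane C–O bonds are cut first, giving an 8‑oxygenated germacra‑1(10)E,4E‑diene. C2–C3 is then unsaturated to the 1(10)E,2Z,4E‑triene, and C5 is joined to C10 across the ten‑membered ring to give ring A of a eudesma‑1,3‑diene. The C13–O and C8–O bonds go back to C–H bonds of α‑santonin.
2. Enabling feature: C10=C1–C2=C3–C4=C5 (the four epoxide carbons plus C2 and C3) is a hexatriene at the olefin level, and its ends C5 and C10 face each other across the ten‑membered ring. Its closed form is the cyclohexa‑1,3‑diene ring A of a 5α‑H,10β‑methyl eudesmane that already carries ring B, the C6 lactone oxygen and the C10 methyl of santonin.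
3. Forward order: santonin's decalin and lactone are kept. Ring A is taken to a masked 1‑en‑3‑one while the lactone becomes the 13‑oxygenated 7(11)‑butenolide and C8 is oxygenated and acylated on the rigid decalin. Ring A is then made the 1,3‑diene, light cleaves C5–C10 to release the ten‑membered ring, diimide saturates C2=C3, and peracid closes both oxiranes.
4. Stereochemistry: C6 comes from santonin. C8 comes from axial SeO2 hydroxylation (8β) followed by Mitsunobu inversion with tiglic acid (8α). The E,Z,E geometry comes from conrotatory opening of the trans‑fused diene. C1, C10, C4 and C5 come from peripheral epoxidation of the two E olefins.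

Key step: step 14

Remark: eudesmane/germacrane numbering and α/β descriptors are used (lactone carbonyl C12, oxymethylene C13); the target is read as (1R,4R,5R,6S,8S,10R)‑1β,10α:4α,5β‑diepoxy‑13‑hydroxy‑8α‑tigloyloxygermacr‑7(11)‑en‑12,6α‑olide.

**Route**

Step 1
Reactants: 1 α‑santonin
Product: 2 α‑tetrahydrosantonin (3‑oxo‑4α‑methyl‑5αH,11βH‑eudesman‑12,6α‑olide)
Conditions: H2 (1 atm), 10 % Pd on carbon, EtOAc, 25 °C; then TsOH·H2O (cat.), 25 °C; recrystallisation
Reagents that add atoms: none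
Why: Heterogeneous catalytic hydrogenation of the cross‑conjugated dienone should deliver hydrogen to C5 from the α‑face, opposite the angular C10 methyl, giving the trans‑fused decalone, and acid‑catalysed enolisation then places the C4 methyl in the equatorial α‑position.

Step 2
Reactants: 2 α‑tetrahydrosantonin
Product: 4 3‑oxo‑4α‑methyl‑5αH‑eudesma‑1,11(13)‑dien‑12,6α‑olide, via 2α,11β‑bis(phenylseleno) keto lactone 3 (not isolated)
Conditions: LDA (2.3 equiv), THF, −78 °C; PhSeCl (2.4 equiv), −78 °C; then H2O2 (30 %), pyridine, CH2Cl2, 0 → 25 °C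
Reagents that add atoms: none
Why: Kinetic double deprotonation (ketone at the C2 methylene, lactone at C11), selenenylation of both enolates and selenoxide syn‑elimination should install the 1‑en‑3‑one and the exocyclic α‑methylene lactone together, because the C2 selenoxide can only eliminate towards C1 and the C11 selenium, which is expected to enter anti to H7, can only eliminate towards the methyl group; no stereocentre is created.

Step 3
Reactants: 4 3‑oxo‑4α‑methyl‑5αH‑eudesma‑1,11(13)‑dien‑12,6α‑olide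
Product: 5 3,3‑(ethylenedioxy)‑4α‑methyl‑5αH‑eudesma‑1,11(13)‑dien‑12,6α‑olide
Conditions: (TMSOCH2)2, TMSOTf (cat.), CH2Cl2, −78 → −20 °C
Reagents that add atoms: 1,2‑bis(trimethylsilyloxy)ethane, C[Si](C)(C)OCCO[Si](C)(C)C
Why: TMSOTf‑catalysed silyl‑transfer ketalisation should convert the enone into its dioxolane without olefin migration (C10 is quaternary), leaving a C1=C2 olefin with no allylic hydrogen (C3 is the ketal carbon, C10 is quaternary) that is therefore inert in the later SeO2 step.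

Step 4
Reactants: 5 3,3‑(ethylenedioxy)‑4α‑methyl‑5αH‑eudesma‑1,11(13)‑dien‑12,6α‑olide
Product: 7 3,3‑(ethylenedioxy)‑13‑hydroxy‑5αH,11βH‑eudesm‑1‑en‑12,6α‑olide, via C13 pinacol boronate 6 (not isolated)
Conditions: B2pin2, CuCl (cat.), Xantphos (cat.), NaOtBu (cat.), MeOH, THF, 25 °C; then NaBO3·4H2O, THF–H2O, 25 °C
Reagents that add atoms: sodium perborate, [Na+].[Na+].O[B-]1(O)OO[B-](O)(O)OO1
Why: Copper‑catalysed conjugate borylation of the α‑methylene lactone (the isolated C1=C2 olefin does not accept boryl‑copper) and oxidation of the C–B bond should place oxygen on C13; C11 is set by protonation of the enolate (11βH expected) and is erased again in step 6.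

Step 5
Reactants: 7 3,3‑(ethylenedioxy)‑13‑hydroxy‑5αH,11βH‑eudesm‑1‑en‑12,6α‑olide
Product: 8 3,3‑(ethylenedioxy)‑13‑oxo‑5αH‑eudesm‑1‑en‑12,6α‑olide (α‑formyl lactone, mainly as its hydroxymethylene enol)
Conditions: Dess–Martin periodinane, pyridine, CH2Cl2, 0 → 25 °C
Reagents that add atoms: none
Why: Dess–Martin oxidation of the primary alcohol should give the α‑formyl lactone, a β‑dicarbonyl compound whose enol is the substrate for the next dehydrogenation.

Step 6
Reactants: 8 3,3‑(ethylenedioxy)‑13‑oxo‑5αH‑eudesm‑1‑en‑12,6α‑olide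
Product: 9 3,3‑(ethylenedioxy)‑13‑oxo‑5αH‑eudesma‑1,7(11)‑dien‑12,6α‑olide
Conditions: DDQ, 1,4‑dioxane, 25 °C
Reagents that add atoms: none
Why: DDQ dehydrogenation of a 2‑hydroxymethylene carbonyl compound proceeds by hydride abstraction from the position allylic to the enol, which here is only C7–H, so the new double bond can only enter C7=C11 whatever the configuration at C11.

Step 7
Reactants: 9 3,3‑(ethylenedioxy)‑13‑oxo‑5αH‑eudesma‑1,7(11)‑dien‑12,6α‑olide
Product: 10 3,3‑(ethylenedioxy)‑13‑hydroxy‑5αH‑eudesma‑1,7(11)‑dien‑12,6α‑olide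
Conditions: NaBH4, CeCl3·7H2O, MeOH, −78 °C
Reagents that add atoms: none
Why: Luche reduction should reduce the aldehyde in 1,2‑fashion only, the lactone carbonyl and the fully substituted β‑carbon C7 being much less reactive.

Step 8
Reactants: 10 3,3‑(ethylenedioxy)‑13‑hydroxy‑5αH‑eudesma‑1,7(11)‑dien‑12,6α‑olide
Product: 11 3,3‑(ethylenedioxy)‑13‑(triisopropylsilyloxy)‑5αH‑eudesma‑1,7(11)‑dien‑12,6α‑olide
Conditions: TIPSCl, imidazole, DMF, 25 °C
Reagents that add atoms: triisopropylsilyl chloride, CC(C)[Si](Cl)(C(C)C)C(C)C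
Why: Silylation of the primary allylic alcohol protects O13 as a group that is not a chromophore at 254 nm, is a poor leaving group towards palladium and survives the acid, oxidant and Mitsunobu steps that follow.

Step 9
Reactants: 11 3,3‑(ethylenedioxy)‑13‑(triisopropylsilyloxy)‑5αH‑eudesma‑1,7(11)‑dien‑12,6α‑olide
Product: 12 3,3‑(ethylenedioxy)‑8β‑hydroxy‑13‑(triisopropylsilyloxy)‑5αH‑eudesma‑1,7(11)‑dien‑12,6α‑olide
Conditions: SeO2, pyridine, 1,4‑dioxane, 80 °C
Reagents that add atoms: selenium dioxide, O=[Se]=O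
Why: In this Riley oxidation (ene reaction then [2,3]‑sigmatropic shift) selenium should bond to C11, the α‑carbon of the enoate, and take hydrogen from the C8 methylene rather than the acyloxy‑deactivated C6 methine, removing the axial 8β‑hydrogen that overlaps with the π system and returning oxygen to the same face to give the axial 8β‑alcohol, while C1=C2 has no allylic hydrogen to offer.

Step 10
Reactants: 12 3,3‑(ethylenedioxy)‑8β‑hydroxy‑13‑(triisopropylsilyloxy)‑5αH‑eudesma‑1,7(11)‑dien‑12,6α‑olide; 13 tiglic acid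
Product: 14 3,3‑(ethylenedioxy)‑8α‑tigloyloxy‑13‑(triisopropylsilyloxy)‑5αH‑eudesma‑1,7(11)‑dien‑12,6α‑olide
Conditions: PPh3, DIAD, toluene, 0 → 25 °C
Reagents that add atoms: tiglic acid (13), C/C=C(\C)C(O)=O
Why: In the Mitsunobu reaction the axial, allylic oxyphosphonium group should be displaced by tiglate in an SN2 process from the open α‑face, inverting C8 to the 8α (S) ester of the target.

Step 11
Reactants: 14 3,3‑(ethylenedioxy)‑8α‑tigloyloxy‑13‑(triisopropylsilyloxy)‑5αH‑eudesma‑1,7(11)‑dien‑12,6α‑olide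
Product: 15 3‑oxo‑8α‑tigloyloxy‑13‑(triisopropylsilyloxy)‑5αH‑eudesma‑1,7(11)‑dien‑12,6α‑olide
Conditions: PPTS, THF–H2O, 45 °C
Reagents that add atoms: water, O
Why: Acid‑catalysed hydrolysis of the dioxolane regenerates the conjugated 1‑en‑3‑one directly, so no base‑mediated dehydrogenation is needed in the presence of the base‑sensitive butenolide.

Step 12
Reactants: 15 3‑oxo‑8α‑tigloyloxy‑13‑(triisopropylsilyloxy)‑5αH‑eudesma‑1,7(11)‑dien‑12,6α‑olide
Product: 16 8α‑tigloyloxy‑3‑(trifluoromethanesulfonyloxy)‑13‑(triisopropylsilyloxy)‑5αH‑eudesma‑1,3,7(11)‑trien‑12,6α‑olide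
Conditions: Tf2O, 2,6‑di‑tert‑butyl‑4‑methylpyridine, CH2Cl2, 0 → 25 °C
Reagents that add atoms: trifluoromethanesulfonic anhydride, O=S(=O)(OS(=O)(=O)C(F)(F)F)C(F)(F)F
Why: O‑Sulfonylation of the enone and loss of H4, the only enolisable proton, should give the 1,3‑dien‑3‑yl triflate under non‑nucleophilic, weakly basic conditions that spare the butenolide.

Step 13
Reactants: 16 8α‑tigloyloxy‑3‑(trifluoromethanesulfonyloxy)‑13‑(triisopropylsilyloxy)‑5αH‑eudesma‑1,3,7(11)‑trien‑12,6α‑olide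
Product: 17 8α‑tigloyloxy‑13‑(triisopropylsilyloxy)‑5αH‑eudesma‑1,3,7(11)‑trien‑12,6α‑olide
Conditions: Pd(OAc)2 (cat.), PPh3, HCO2H, Bu3N, DMF, 40 °C
Reagents that add atoms: none
Why: Palladium‑catalysed formate reduction of an enol triflate (fast oxidative addition of C–OTf to zerovalent palladium, formate‑to‑hydride exchange with loss of CO2, reductive elimination) should give the homoannular 1,3‑diene without moving the double bonds and faster than any ionisation of the hindered equatorial allylic ester.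

Step 14
Reactants: 17 8α‑tigloyloxy‑13‑(triisopropylsilyloxy)‑5αH‑eudesma‑1,3,7(11)‑trien‑12,6α‑olide
Product: 18 (1(10)E,2Z,4E)‑8α‑tigloyloxy‑13‑(triisopropylsilyloxy)germacra‑1(10),2,4,7(11)‑tetraen‑12,6α‑olide
Conditions: hν (254 nm, low‑pressure Hg lamp, quartz), degassed MeOH–THF, −20 °C, to the photostationary mixture; solution kept at −20 °C and used directly
Reagents that add atoms: none
Why: Excitation of the s‑cis diene of ring A triggers a conrotatory 6π‑electrocyclic opening in which the C5–C10 σ bond is cleaved and the 1(10) and 4,5 double bonds are formed, the closest known reaction type being the photochemical opening of trans‑fused bicyclic cyclohexa‑1,3‑dienes to cyclodeca‑1,3,5‑trienes, as in the provitamin D to previtamin D conversion. No ring is closed: rings A and B merge into the ten‑membered carbocycle by scission of their shared bond, so no mode of closure applies. No stereocentre is created; the trans relation of 5α‑H and 10β‑CH3 combined with conrotation fixes the E geometry of both trisubstituted olefins, and the central C2=C3 olefin stays Z. The step needs the diene to be the absorbing unit and the triene to survive: at 254 nm the diene (maximum near 260 nm) should take up almost all the light, since the butenolide and tiglate absorb near 220 nm, and ring opening from the excited diene is expected to outrun energy transfer to them. Working at −20 °C and stopping at the photostationary mixture suppresses thermal disrotatory reclosure to a cis‑fused diene; unconverted 17 is removed after step 15.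

Step 15
Reactants: 18 (1(10)E,2Z,4E)‑8α‑tigloyloxy‑13‑(triisopropylsilyloxy)germacra‑1(10),2,4,7(11)‑tetraen‑12,6α‑olide
Product: 19 (1(10)E,4E)‑8α‑tigloyloxy‑13‑(triisopropylsilyloxy)germacra‑1(10),4,7(11)‑trien‑12,6α‑olide
Conditions: KO2CN=NCO2K, AcOH, MeOH–THF, −20 → −10 °C (added to the cold photolysate); chromatography on Et3N‑deactivated silica at 0–5 °C
Reagents that add atoms: none
Why: Diimide reduction (concerted syn transfer of H2) should saturate the cis‑disubstituted central olefin of the strained triene much faster than the trisubstituted E olefins or the polarised, more substituted enoate olefins.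

Step 16
Reactants: 19 (1(10)E,4E)‑8α‑tigloyloxy‑13‑(triisopropylsilyloxy)germacra‑1(10),4,7(11)‑trien‑12,6α‑olide
Product: 20 1β,10α:4α,5β‑diepoxy‑8α‑tigloyloxy‑13‑(triisopropylsilyloxy)germacr‑7(11)‑en‑12,6α‑olide
Conditions: mCPBA (2.5 equiv), CH2Cl2–aq. NaHCO3 (two‑phase), 0 °C
Reagents that add atoms: meta‑chloroperbenzoic acid, OOC(=O)c1cccc(Cl)c1
Why: In this Prilezhaev epoxidation the peracid should attack each E‑trisubstituted olefin from the ring periphery in the conformer that holds C14 and C15 on the β‑face, giving the 1β,10α and 4α,5β oxiranes (1R,10R,4R,5R), while the electron‑poor butenolide and tiglate olefins do not react.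

Step 17
Reactants: 20 1β,10α:4α,5β‑diepoxy‑8α‑tigloyloxy‑13‑(triisopropylsilyloxy)germacr‑7(11)‑en‑12,6α‑olide
Product: 21 CNP0111480.1 (1β,10α:4α,5β‑diepoxy‑13‑hydroxy‑8α‑tigloyloxygermacr‑7(11)‑en‑12,6α‑olide)
Conditions: HF·pyridine, pyridine, THF, 0 °C
Reagents that add atoms: none
Why: Fluoride‑induced cleavage of the Si–O bond under pyridine‑buffered conditions should free the C13 alcohol without opening the oxiranes or promoting acyl migration from O8 to O13.

**Compound list**

1 | α‑santonin | C[C@H]1[C@@H]2CC[C@]3(C=CC(=O)C(=C3[C@H]2OC1=O)C)C | starting material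
2 | α‑tetrahydrosantonin (3‑oxo‑4α‑methyl‑5αH,11βH‑eudesman‑12,6α‑olide) | C[C@H]1[C@@H]2CC[C@@]3(C)CCC(=O)[C@@H](C)[C@@H]3[C@H]2OC1=O | intermediate
3 | 2α,11β‑bis(phenylseleno)‑3‑oxo‑4α‑methyl‑5αH‑eudesman‑12,6α‑olide (expected configuration) | C[C@@]1([Se]c4ccccc4)[C@@H]2CC[C@@]3(C)C[C@@H]([Se]c4ccccc4)C(=O)[C@@H](C)[C@@H]3[C@H]2OC1=O | intermediate (not isolated)
4 | 3‑oxo‑4α‑methyl‑5αH‑eudesma‑1,11(13)‑dien‑12,6α‑olide | C=C1[C@@H]2CC[C@@]3(C)C=CC(=O)[C@@H](C)[C@@H]3[C@H]2OC1=O | intermediate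
5 | 3,3‑(ethylenedioxy)‑4α‑methyl‑5αH‑eudesma‑1,11(13)‑dien‑12,6α‑olide | C=C1[C@@H]2CC[C@@]3(C)C=CC4(OCCO4)[C@@H](C)[C@@H]3[C@H]2OC1=O | intermediate
6 | 3,3‑(ethylenedioxy)‑13‑(4,4,5,5‑tetramethyl‑1,3,2‑dioxaborolan‑2‑yl)‑5αH,11βH‑eudesm‑1‑en‑12,6α‑olide | CC1(C)OB(C[C@H]2[C@@H]3CC[C@@]4(C)C=CC5(OCCO5)[C@@H](C)[C@@H]4[C@H]3OC2=O)OC1(C)C | intermediate (not isolated)
7 | 3,3‑(ethylenedioxy)‑13‑hydroxy‑5αH,11βH‑eudesm‑1‑en‑12,6α‑olide (11βH epimer drawn; C11 is erased in step 6) | OC[C@H]1[C@@H]2CC[C@@]3(C)C=CC4(OCCO4)[C@@H](C)[C@@H]3[C@H]2OC1=O | intermediate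
8 | 3,3‑(ethylenedioxy)‑13‑oxo‑5αH‑eudesm‑1‑en‑12,6α‑olide (C11 labile, largely enolised) | O=CC1[C@@H]2CC[C@@]3(C)C=CC4(OCCO4)[C@@H](C)[C@@H]3[C@H]2OC1=O | intermediate
9 | 3,3‑(ethylenedioxy)‑13‑oxo‑5αH‑eudesma‑1,7(11)‑dien‑12,6α‑olide | O=CC1=C2CC[C@@]3(C)C=CC4(OCCO4)[C@@H](C)[C@@H]3[C@H]2OC1=O | intermediate
10 | 3,3‑(ethylenedioxy)‑13‑hydroxy‑5αH‑eudesma‑1,7(11)‑dien‑12,6α‑olide | OCC1=C2CC[C@@]3(C)C=CC4(OCCO4)[C@@H](C)[C@@H]3[C@H]2OC1=O | intermediate
11 | 3,3‑(ethylenedioxy)‑13‑(triisopropylsilyloxy)‑5αH‑eudesma‑1,7(11)‑dien‑12,6α‑olide | CC(C)[Si](OCC1=C2CC[C@@]3(C)C=CC4(OCCO4)[C@@H](C)[C@@H]3[C@H]2OC1=O)(C(C)C)C(C)C | intermediate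
12 | 3,3‑(ethylenedioxy)‑8β‑hydroxy‑13‑(triisopropylsilyloxy)‑5αH‑eudesma‑1,7(11)‑dien‑12,6α‑olide | CC(C)[Si](OCC1=C2[C@H](O)C[C@@]3(C)C=CC4(OCCO4)[C@@H](C)[C@@H]3[C@H]2OC1=O)(C(C)C)C(C)C | intermediate
13 | tiglic acid | C/C=C(\C)C(O)=O | starting material
14 | 3,3‑(ethylenedioxy)‑8α‑tigloyloxy‑13‑(triisopropylsilyloxy)‑5αH‑eudesma‑1,7(11)‑dien‑12,6α‑olide | C/C=C(\C)C(=O)O[C@H]1C[C@@]2(C)C=CC3(OCCO3)[C@@H](C)[C@@H]2[C@H]2OC(=O)C(CO[Si](C(C)C)(C(C)C)C(C)C)=C12 | intermediate
15 | 3‑oxo‑8α‑tigloyloxy‑13‑(triisopropylsilyloxy)‑5αH‑eudesma‑1,7(11)‑dien‑12,6α‑olide | C/C=C(\C)C(=O)O[C@H]1C[C@@]2(C)C=CC(=O)[C@@H](C)[C@@H]2[C@H]2OC(=O)C(CO[Si](C(C)C)(C(C)C)C(C)C)=C12 | intermediate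
16 | 8α‑tigloyloxy‑3‑(trifluoromethanesulfonyloxy)‑13‑(triisopropylsilyloxy)‑5αH‑eudesma‑1,3,7(11)‑trien‑12,6α‑olide | C/C=C(\C)C(=O)O[C@H]1C[C@@]2(C)C=CC(OS(=O)(=O)C(F)(F)F)=C(C)[C@@H]2[C@H]2OC(=O)C(CO[Si](C(C)C)(C(C)C)C(C)C)=C12 | intermediate
17 | 8α‑tigloyloxy‑13‑(triisopropylsilyloxy)‑5αH‑eudesma‑1,3,7(11)‑trien‑12,6α‑olide | C/C=C(\C)C(=O)O[C@H]1C[C@@]2(C)C=CC=C(C)[C@@H]2[C@H]2OC(=O)C(CO[Si](C(C)C)(C(C)C)C(C)C)=C12 | intermediate (key‑step precursor)
18 | (1(10)E,2Z,4E)‑8α‑tigloyloxy‑13‑(triisopropylsilyloxy)germacra‑1(10),2,4,7(11)‑tetraen‑12,6α‑olide | C/C=C(\C)C(=O)O[C@H]1C/C(C)=C/C=C\C(C)=C\[C@H]2OC(=O)C(CO[Si](C(C)C)(C(C)C)C(C)C)=C12 | intermediate (key‑step product)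
19 | (1(10)E,4E)‑8α‑tigloyloxy‑13‑(triisopropylsilyloxy)germacra‑1(10),4,7(11)‑trien‑12,6α‑olide | C/C=C(\C)C(=O)O[C@H]1C/C(C)=C/CC/C(C)=C/[C@H]2OC(=O)C(CO[Si](C(C)C)(C(C)C)C(C)C)=C12 | intermediate
20 | 1β,10α:4α,5β‑diepoxy‑8α‑tigloyloxy‑13‑(triisopropylsilyloxy)germacr‑7(11)‑en‑12,6α‑olide | C/C=C(\C)C(=O)O[C@H]1C[C@@]2(C)O[C@@H]2CC[C@@]2(C)O[C@@H]2[C@H]2OC(=O)C(CO[Si](C(C)C)(C(C)C)C(C)C)=C12 | intermediate
21 | CNP0111480.1 (1β,10α:4α,5β‑diepoxy‑13‑hydroxy‑8α‑tigloyloxygermacr‑7(11)‑en‑12,6α‑olide) | C/C=C(\C)C(=O)O[C@H]1C[C@@]2(C)O[C@@H]2CC[C@@]2(C)O[C@@H]2[C@H]2OC(=O)C(CO)=C12 | target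

**Count and risks**

Total steps: 17. Longest linear sequence: 17 steps, from α‑santonin 1 to 21; tiglic acid 13 is used as bought.

The three steps judged most likely to fail:

Step 9 (allylic hydroxylation). The ene reaction at the electron‑poor tetrasubstituted olefin may be slow, so that over‑oxidation to the enone, attack at C6–H or acid‑induced loss of the dioxolane compete, and oxygen delivery may not be purely axial. The fallback sets out from 11: allylic oxidation with CrO3–3,5‑dimethylpyrazole (CH2Cl2, −20 °C) takes C8 to the ketone 3,3‑(ethylenedioxy)‑8‑oxo‑13‑(triisopropylsilyloxy)‑5αH‑eudesma‑1,7(11)‑dien‑12,6α‑olide F1. Luche reduction (NaBH4, CeCl3·7H2O, MeOH, −78 °C), with hydride entering from the α‑face away from the axial C10 methyl, then returns to the route at 12.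

Step 10 (Mitsunobu esterification). Anti elimination of the activated axial alcohol towards C9 (H9α is antiperiplanar), or slow activation next to the C10 methyl, may outrun substitution by the weakly acidic tiglic acid. The fallback sets out from 12 and separates inversion from acylation: a Mitsunobu reaction with the much more acidic chloroacetic acid (PPh3, DIAD, toluene) gives 8α‑(chloroacetoxy)‑3,3‑(ethylenedioxy)‑13‑(triisopropylsilyloxy)‑5αH‑eudesma‑1,7(11)‑dien‑12,6α‑olide F2. Thiourea (NaHCO3, EtOH, 25 °C) frees the equatorial alcohol 3,3‑(ethylenedioxy)‑8α‑hydroxy‑13‑(triisopropylsilyloxy)‑5αH‑eudesma‑1,7(11)‑dien‑12,6α‑olide F3. Yamaguchi esterification with tiglic acid 13 (2,4,6‑trichlorobenzoyl chloride, Et3N, DMAP, toluene) rejoins the route at 14.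

Step 16 (double epoxidation). Facial selectivity at the C1(10) olefin may be poor if a second ring conformer of 19 is populated, and the intermediate mono‑epoxide may undergo acid‑induced transannular cyclisation. The fallback sets out from 19 and uses reagent control instead of substrate control: Shi epoxidation (D‑fructose‑derived ketone, Oxone, K2CO3‑buffered MeCN–dimethoxymethane–H2O, 0 °C) transfers oxygen to E‑trisubstituted olefins in the (R,R) sense needed at C1/C10 and C4/C5 under non‑acidic conditions and leads directly to 20; this fallback makes no new compound (F0).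

**Further compounds**

F1 | step 9 | 3,3‑(ethylenedioxy)‑8‑oxo‑13‑(triisopropylsilyloxy)‑5αH‑eudesma‑1,7(11)‑dien‑12,6α‑olide | CC(C)[Si](OCC1=C2C(=O)C[C@@]3(C)C=CC4(OCCO4)[C@@H](C)[C@@H]3[C@H]2OC1=O)(C(C)C)C(C)C
F2 | step 10 | 8α‑(chloroacetoxy)‑3,3‑(ethylenedioxy)‑13‑(triisopropylsilyloxy)‑5αH‑eudesma‑1,7(11)‑dien‑12,6α‑olide | ClCC(=O)O[C@H]1C[C@@]2(C)C=CC3(OCCO3)[C@@H](C)[C@@H]2[C@H]2OC(=O)C(CO[Si](C(C)C)(C(C)C)C(C)C)=C12
F3 | step 10 | 3,3‑(ethylenedioxy)‑8α‑hydroxy‑13‑(triisopropylsilyloxy)‑5αH‑eudesma‑1,7(11)‑dien‑12,6α‑olide | O[C@H]1C[C@@]2(C)C=CC3(OCCO3)[C@@H](C)[C@@H]2[C@H]2OC(=O)C(CO[Si](C(C)C)(C(C)C)C(C)C)=C12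
F0 | step 16 | none | none
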